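**Retrosynthetic overview**
1. Artopetelin C ⇐ tris-TBS ether 16 (global desilylation, last step).
2. Furan ring (formed last): the C3–C3a bond joins the α-carbon of an aryl methyl ketone, made electrophilic as α-bromoketone 9 (an enolonium equivalent), to the free ortho carbon of phenol 14. Both carbons are natively nucleophilic. O1–C2 then closes by cyclodehydration.
3. 9 ⇐ 3,5-dihydroxyacetophenone: double O-tert-prenylation and double aromatic Claisen place both prenyl groups beside the acetyl group; one prenyl/OH pair is then closed to the chroman (first ring formed).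
4. 14 ⇐ phloroglucinol: bis-silylation, O-prenylation, Claisen to put the 1,1-dimethylallyl group between OH and OTBS.
5. Ring order: chroman → furan; both benzene rings are bought.

Assumption: the target has no stereocentre and no configurationally stable axis, so it is a single achiral compound and no stereocontrol is needed.

**Route**

Step 1
Reactants: 1 1-(3,5-dihydroxyphenyl)ethan-1-one; 2 tert-butyl 2-methylbut-3-en-2-yl carbonate (2.4 equiv)
Product: 3 1-[3,5-bis(2-methylbut-3-en-2-yloxy)phenyl]ethan-1-one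
Conditions: Pd(PPh3)4 (5 mol%), THF, 0 °C → rt
Reagents that add atoms: none
Why: Pd(0) ionises the tertiary carbonate to a π-prenyl complex and the phenoxide attacks its more substituted terminus at low temperature, giving the 1,1-dimethylallyl aryl ethers (Tsuji–Trost O-allylation with branched selectivity).

Step 2
Reactants: 3 1-[3,5-bis(2-methylbut-3-en-2-yloxy)phenyl]ethan-1-one
Product: 4 1-[3,5-dihydroxy-2,6-bis(3-methylbut-2-en-1-yl)phenyl]ethan-1-one
Conditions: PhMe, 110 °C, sealed tube
Reagents that add atoms: none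
Why: Two aromatic Claisen [3,3] rearrangements deliver prenyl groups to C2 and C6, the sites favoured both by the meta-acyl group (directs towards itself) and by the meta-oxygen (directs para to itself), with C4 the minor site.

Step 3
Reactants: 4 1-[3,5-dihydroxy-2,6-bis(3-methylbut-2-en-1-yl)phenyl]ethan-1-one
Product: 5 1-[7-hydroxy-2,2-dimethyl-6-(3-methylbut-2-en-1-yl)chroman-5-yl]ethan-1-one
Conditions: Amberlyst-15, PhMe, 40 °C, stopped at about 50% conversion, 4 recycled
Reagents that add atoms: none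
Why: Acid-catalysed Markovnikov hydroalkoxylation through the tertiary prenyl cation closes one of the two equivalent prenyl/OH pairs to the 2,2-dimethylchroman, and partial conversion keeps the bis-chroman low (about 40% per pass, about 80% based on recovered 4).

Step 4
Reactants: 5 1-[7-hydroxy-2,2-dimethyl-6-(3-methylbut-2-en-1-yl)chroman-5-yl]ethan-1-one
Product: 6 1-[7-(tert-butyldimethylsilyloxy)-2,2-dimethyl-6-(3-methylbut-2-en-1-yl)chroman-5-yl]ethan-1-one
Conditions: TBSCl, imidazole, DMF, rt
Reagents that add atoms: tert-butyldimethylsilyl chloride CC(C)(C)[Si](C)(C)Cl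
Why: Standard phenol silylation masks the last B-ring OH so that it can neither be alkylated nor close a second chroman later.

Step 5
Reactants: 6 1-[7-(tert-butyldimethylsilyloxy)-2,2-dimethyl-6-(3-methylbut-2-en-1-yl)chroman-5-yl]ethan-1-one
Product: 9 2-bromo-1-[7-(tert-butyldimethylsilyloxy)-2,2-dimethyl-6-(3-methylbut-2-en-1-yl)chroman-5-yl]ethan-1-one, via lithium enolate 7 (not isolated), via TMS enol ether 8 (not isolated)
Conditions: LiHMDS, THF, −78 °C; TMSCl; then NBS, −78 → 0 °C
Reagents that add atoms: lithium bis(trimethylsilyl)amide [Li]N([Si](C)(C)C)[Si](C)(C)C (Li only in 7); chlorotrimethylsilane C[Si](C)(C)Cl (TMS only in 8); N-bromosuccinimide O=C1CCC(=O)N1Br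
Why: Kinetic enolisation at the only enolisable position, O-silylation and electrophilic bromination of the silyl enol ether (far more nucleophilic than the prenyl alkene or the arene at −78 °C) turn the ketone α-carbon into an electrophile, i.e. an enolonium equivalent.

Step 6
Reactants: 10 benzene-1,3,5-triol (phloroglucinol)
Product: 11 3,5-bis(tert-butyldimethylsilyloxy)phenol
Conditions: TBSCl (2.0 equiv), imidazole, DMF, 0 °C → rt
Reagents that add atoms: tert-butyldimethylsilyl chloride CC(C)(C)[Si](C)(C)Cl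
Why: Statistical bis-silylation of the C3-symmetric triol gives the bis-ether as the main separable product (about 50%), and the mono- and tris-silyl by-products can be recycled.

Step 7
Reactants: 11 3,5-bis(tert-butyldimethylsilyloxy)phenol; 12 3-methylbut-2-en-1-ol
Product: 13 1,3-bis(tert-butyldimethylsilyloxy)-5-(3-methylbut-2-en-1-yloxy)benzene
Conditions: PPh3, DIAD, THF, 0 °C → rt
Reagents that add atoms: none
Why: Mitsunobu etherification of the single free phenol with the primary allylic alcohol proceeds under neutral conditions that leave the aryl silyl ethers untouched.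

Step 8
Reactants: 13 1,3-bis(tert-butyldimethylsilyloxy)-5-(3-methylbut-2-en-1-yloxy)benzene
Product: 14 3,5-bis(tert-butyldimethylsilyloxy)-2-(2-methylbut-3-en-2-yl)phenol
Conditions: PhNEt2, 190 °C
Reagents that add atoms: none
Why: Aromatic Claisen [3,3] rearrangement of the prenyl ether bonds the dimethyl-substituted allyl terminus to the ortho carbon (the two ortho sites are equivalent), giving the 1,1-dimethylallyl phenol with its OH now flanked by a quaternary carbon and one free ortho C–H.

Step 9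
Reactants: 9 2-bromo-1-[7-(tert-butyldimethylsilyloxy)-2,2-dimethyl-6-(3-methylbut-2-en-1-yl)chroman-5-yl]ethan-1-one; 14 3,5-bis(tert-butyldimethylsilyloxy)-2-(2-methylbut-3-en-2-yl)phenol (1.5 equiv)
Product: 16 4,6-bis(tert-butyldimethylsilyloxy)-2-[7-(tert-butyldimethylsilyloxy)-2,2-dimethyl-6-(3-methylbut-2-en-1-yl)chroman-5-yl]-7-(2-methylbut-3-en-2-yl)benzofuran, via o-hydroxybenzyl ketone 15 (not isolated)
Conditions: neutral Al2O3, xylene, 130 °C
Reagents that add atoms: none
Why: α-Bromoketone 9 is an enolonium equivalent, so the ketone α-carbon and the phenol ortho carbon (both natively nucleophilic) are joined by alumina-promoted ortho-C-alkylation of the neutral phenol, whose oxygen is shielded by the adjacent quaternary carbon and whose other ortho site is blocked, and ketone 15 then cyclodehydrates to the aromatic furan (interrupted Feist–Benary-type phenol/α-bromoketone annulation, known for simple phenols to give 2-arylbenzofurans), which fixes the 1,1-dimethylallyl group at C7.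

Step 10
Reactants: 16 4,6-bis(tert-butyldimethylsilyloxy)-2-[7-(tert-butyldimethylsilyloxy)-2,2-dimethyl-6-(3-methylbut-2-en-1-yl)chroman-5-yl]-7-(2-methylbut-3-en-2-yl)benzofuran
Product: 17 Artopetelin C
Conditions: TBAF (3.3 equiv), AcOH (3.3 equiv), THF, 0 °C → rt, Ar
Reagents that add atoms: none
Why: Buffered fluoride desilylation frees the three phenols without acid, so neither the prenyl/OH pair nor the 1,1-dimethylallyl/OH pair cyclises.

**Compound list**
1 | 1-(3,5-dihydroxyphenyl)ethan-1-one | CC(=O)c1cc(O)cc(O)c1 | starting material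
2 | tert-butyl 2-methylbut-3-en-2-yl carbonate | C=CC(C)(C)OC(=O)OC(C)(C)C | starting material
3 | 1-[3,5-bis(2-methylbut-3-en-2-yloxy)phenyl]ethan-1-one | CC(=O)c1cc(OC(C)(C)C=C)cc(OC(C)(C)C=C)c1 | intermediate
4 | 1-[3,5-dihydroxy-2,6-bis(3-methylbut-2-en-1-yl)phenyl]ethan-1-one | CC(=O)c1c(CC=C(C)C)c(O)cc(O)c1CC=C(C)C | intermediate
5 | 1-[7-hydroxy-2,2-dimethyl-6-(3-methylbut-2-en-1-yl)chroman-5-yl]ethan-1-one | CC(=O)c1c(CC=C(C)C)c(O)cc2OC(C)(C)CCc12 | intermediate
6 | 1-[7-(tert-butyldimethylsilyloxy)-2,2-dimethyl-6-(3-methylbut-2-en-1-yl)chroman-5-yl]ethan-1-one | CC(=O)c1c(CC=C(C)C)c(O[Si](C)(C)C(C)(C)C)cc2OC(C)(C)CCc12 | intermediate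
7 | lithium enolate of 6 | C=C(O[Li])c1c(CC=C(C)C)c(O[Si](C)(C)C(C)(C)C)cc2OC(C)(C)CCc12 | intermediate (not isolated)
8 | trimethylsilyl enol ether of 6 | C=C(O[Si](C)(C)C)c1c(CC=C(C)C)c(O[Si](C)(C)C(C)(C)C)cc2OC(C)(C)CCc12 | intermediate (not isolated)
9 | 2-bromo-1-[7-(tert-butyldimethylsilyloxy)-2,2-dimethyl-6-(3-methylbut-2-en-1-yl)chroman-5-yl]ethan-1-one | O=C(CBr)c1c(CC=C(C)C)c(O[Si](C)(C)C(C)(C)C)cc2OC(C)(C)CCc12 | intermediate
10 | benzene-1,3,5-triol (phloroglucinol) | Oc1cc(O)cc(O)c1 | starting material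
11 | 3,5-bis(tert-butyldimethylsilyloxy)phenol | Oc1cc(O[Si](C)(C)C(C)(C)C)cc(O[Si](C)(C)C(C)(C)C)c1 | intermediate
12 | 3-methylbut-2-en-1-ol (prenol) | CC(C)=CCO | starting material
13 | 1,3-bis(tert-butyldimethylsilyloxy)-5-(3-methylbut-2-en-1-yloxy)benzene | CC(C)=CCOc1cc(O[Si](C)(C)C(C)(C)C)cc(O[Si](C)(C)C(C)(C)C)c1 | intermediate
14 | 3,5-bis(tert-butyldimethylsilyloxy)-2-(2-methylbut-3-en-2-yl)phenol | C=CC(C)(C)c1c(O)cc(O[Si](C)(C)C(C)(C)C)cc1O[Si](C)(C)C(C)(C)C | intermediate
15 | 2-[2-hydroxy-3-(2-methylbut-3-en-2-yl)-4,6-bis(tert-butyldimethylsilyloxy)phenyl]-1-[7-(tert-butyldimethylsilyloxy)-2,2-dimethyl-6-(3-methylbut-2-en-1-yl)chroman-5-yl]ethan-1-one | C=CC(C)(C)c1c(O)c(CC(=O)c2c(CC=C(C)C)c(O[Si](C)(C)C(C)(C)C)cc3OC(C)(C)CCc23)c(O[Si](C)(C)C(C)(C)C)cc1O[Si](C)(C)C(C)(C)C | intermediate (not isolated)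
16 | 4,6-bis(tert-butyldimethylsilyloxy)-2-[7-(tert-butyldimethylsilyloxy)-2,2-dimethyl-6-(3-methylbut-2-en-1-yl)chroman-5-yl]-7-(2-methylbut-3-en-2-yl)benzofuran | C=CC(C)(C)c1c(O[Si](C)(C)C(C)(C)C)cc(O[Si](C)(C)C(C)(C)C)c2cc(-c3c(CC=C(C)C)c(O[Si](C)(C)C(C)(C)C)cc4OC(C)(C)CCc34)oc12 | intermediate
17 | Artopetelin C, 2-[7-hydroxy-2,2-dimethyl-6-(3-methylbut-2-en-1-yl)chroman-5-yl]-7-(2-methylbut-3-en-2-yl)benzofuran-4,6-diol | C=CC(C)(C)c1c(O)cc(O)c2cc(-c3c(CC=C(C)C)c(O)cc4c3CCC(C)(C)O4)oc12 | target

**Step count and risks**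
Total step count: 10. Longest linear sequence: 7 (steps 1, 2, 3, 4, 5, 9, 10).

Most likely to fail:

Step 9 (alumina annulation). Possible problems are O- instead of C-alkylation, loss of silyl groups on hot alumina, and slow cyclodehydration at the di-ortho-substituted ketone. Fallback, setting out from 14 and coming back at 15: the C3–C3a bond is made by normal-polarity cross-coupling. Phenol 14 is iodinated at its only free ortho carbon (NIS, CH2Cl2, 0 °C) to give 2-iodo-6-(2-methylbut-3-en-2-yl)-3,5-bis(tert-butyldimethylsilyloxy)phenol F1. Pd-catalysed enolate arylation of ketone 6 with F1 (Pd2(dba)3, XPhos, NaOtBu, PhMe, 80 °C) gives 15, which is closed to 16 with PPTS or TFA in a separate, independently tunable operation.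

Step 3 (mono-cyclisation of two equivalent prenyl/OH pairs; statistical, with over-cyclisation to the bis-chroman). Fallback, setting out from 1 and coming back at 5: the two ortho units are built one at a time. Compound 1 is mono-etherified with one equivalent of 2 under Pd(PPh3)4 (3 is the reusable by-product) to 1-[3-hydroxy-5-(2-methylbut-3-en-2-yloxy)phenyl]ethan-1-one F2. Claisen rearrangement gives 1-[3,5-dihydroxy-2-(3-methylbut-2-en-1-yl)phenyl]ethan-1-one F3. Its single prenyl group is cyclised with acid to completion, giving 1-(7-hydroxy-2,2-dimethylchroman-5-yl)ethan-1-one F4. A second Pd O-allylation with 2 gives 1-[2,2-dimethyl-7-(2-methylbut-3-en-2-yloxy)chroman-5-yl]ethan-1-one F5, and its Claisen rearrangement (C6 favoured over C8 by the acyl and ring-oxygen substituents) delivers 5.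

Step 2 (regiochemistry of the double Claisen: some migration to C4, and thermal loss of isoprene). Fallback, setting out from 1 and coming back at 4: the prenyl groups are installed by cross-coupling instead of sigmatropic shift. Compound 1 is silylated to 1-[3,5-bis(tert-butyldimethylsilyloxy)phenyl]ethan-1-one F6. NBS dibromination at the two positions flanking the acetyl group (the carbon between the two silyloxy groups is shielded) gives 1-[2,6-dibromo-3,5-bis(tert-butyldimethylsilyloxy)phenyl]ethan-1-one F7. Double Stille coupling with tributyl(3-methylbut-2-en-1-yl)stannane and Pd(PPh3)4 gives 1-[3,5-bis(tert-butyldimethylsilyloxy)-2,6-bis(3-methylbut-2-en-1-yl)phenyl]ethan-1-one F8, which TBAF desilylates to 4.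

**Further compounds**
F1 | step 9 | 2-iodo-6-(2-methylbut-3-en-2-yl)-3,5-bis(tert-butyldimethylsilyloxy)phenol | C=CC(C)(C)c1c(O)c(I)c(O[Si](C)(C)C(C)(C)C)cc1O[Si](C)(C)C(C)(C)C
F2 | step 3 | 1-[3-hydroxy-5-(2-methylbut-3-en-2-yloxy)phenyl]ethan-1-one | CC(=O)c1cc(O)cc(OC(C)(C)C=C)c1
F3 | step 3 | 1-[3,5-dihydroxy-2-(3-methylbut-2-en-1-yl)phenyl]ethan-1-one | CC(=O)c1cc(O)cc(O)c1CC=C(C)C
F4 | step 3 | 1-(7-hydroxy-2,2-dimethylchroman-5-yl)ethan-1-one | CC(=O)c1cc(O)cc2OC(C)(C)CCc12
F5 | step 3 | 1-[2,2-dimethyl-7-(2-methylbut-3-en-2-yloxy)chroman-5-yl]ethan-1-one | CC(=O)c1cc(OC(C)(C)C=C)cc2OC(C)(C)CCc12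
F6 | step 2 | 1-[3,5-bis(tert-butyldimethylsilyloxy)phenyl]ethan-1-one | CC(=O)c1cc(O[Si](C)(C)C(C)(C)C)cc(O[Si](C)(C)C(C)(C)C)c1
F7 | step 2 | 1-[2,6-dibromo-3,5-bis(tert-butyldimethylsilyloxy)phenyl]ethan-1-one | CC(=O)c1c(Br)c(O[Si](C)(C)C(C)(C)C)cc(O[Si](C)(C)C(C)(C)C)c1Br
F8 | step 2 | 1-[3,5-bis(tert-butyldimethylsilyloxy)-2,6-bis(3-methylbut-2-en-1-yl)phenyl]ethan-1-one | CC(=O)c1c(CC=C(C)C)c(O[Si](C)(C)C(C)(C)C)cc(O[Si](C)(C)C(C)(C)C)c1CC=C(C)C
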